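**Retrosynthetic overview**

1. Target ⇐ removal of the two lactone carbonyl oxygens (C9, C9') from an endo,endo 8-hydroxy dilactone; the bicycle and all four stereocentres are already in place.
2. ⇐ α-hydroxylation at one ring-fusion carbon of a C2-symmetric endo,endo dilactone (the cis fusion fixes the new centre).
3. ⇐ catalyst-controlled double syn-hydrogenation of a planar, achiral bis(enol lactone), a 3,6-diarylfuro[3,4-c]furan-1,4-dione; this sets C7, C8, C7' and C8' together and forces both aryls endo.
4. ⇐ double dehydrogenation of the racemic exo,exo dilactone ⇐ oxidative 8–8' coupling of two ferulic acids with double quinone-methide lactonisation. Ring A and ring B close together in this first step and stay closed to the end.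

Assumption: the SMILES is read as (1S,2S,5R,6R)-2,6-bis(4-hydroxy-3-methoxyphenyl)-3,7-dioxabicyclo[3.3.0]octan-1-ol, with both aryl groups endo (trans to the ring-fusion OH and H), not the common exo,exo isomer.

Locants used below (lignan style): C7/C7' benzylic, C8/C8' ring fusion (C8 carries OH in the target), C9/C9' the remaining ring carbons; ring A holds C7' and C9, ring B holds C7 and C9'; exo = aryl cis to the ring-fusion substituents, endo = trans.

**Route**

Step 1
Reactants: 1 ferulic acid (2 equiv)
Product: 3 rac-(1S,2S,5S,6S)-2,6-bis(4-hydroxy-3-methoxyphenyl)-3,7-dioxabicyclo[3.3.0]octane-4,8-dione (racemic exo,exo dilactone), via bis(quinone methide) diacid 2 (not isolated)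
Conditions: FeCl3·6H2O (1.1 equiv), acetone/H2O, rt
Reagents that add atoms: none
Why: Oxidative phenol coupling followed by double quinone-methide lactonisation, as in lignan biosynthesis: trivalent iron gives the ferulate phenoxy radical, two radicals join C8–C8' to 2, and each carboxyl adds to the quinone-methide carbon of the other half (C9–O–C7' closes ring A, C9'–O–C7 closes ring B); the ring fusion can only be cis and allylic strain in the quinone methide puts both aryls exo, so 3 is one racemic diastereomer whose configuration is deliberately erased in step 2.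

Step 2
Reactants: 3 racemic exo,exo dilactone
Product: 5 3,6-bis(4-hydroxy-3-methoxyphenyl)furo[3,4-c]furan-1,4-dione (planar, achiral bis(enol lactone)), via half-dehydrogenated lactone 4 (not isolated)
Conditions: DDQ (2.3 equiv), 1,4-dioxane, 90 °C
Reagents that add atoms: none
Why: Proposed new method: with the 4-OH free, DDQ takes hydride from the benzylic C7–H (giving the acyloxy-substituted p-hydroxybenzyl cation, i.e. the protonated quinone methide), loss of the acidic C8–H beside the lactone carbonyl then forms the enol-lactone C7=C8 bond, and the same sequence on the second half (through 4) gives planar, achiral, fully conjugated 5, the lactone analogue of the diketopyrrolopyrrole chromophore; closest known reaction: DDQ dehydrogenation of flavanones to flavones (O–CH(Ar)–CH–C=O to O–C(Ar)=C–C=O).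

Step 3
Reactants: 5 bis(enol lactone)
Product: 7 (1S,2R,5S,6R)-2,6-bis(4-hydroxy-3-methoxyphenyl)-3,7-dioxabicyclo[3.3.0]octane-4,8-dione (endo,endo dilactone, C2-symmetric), via half-hydrogenated lactone 6 (not isolated)
Conditions: Ru(OAc)2(BINAP) (2 mol %, enantiomer giving the (1S,2R,5S,6R) dilactone), H2 (80 bar), CH2Cl2/CF3CH2OH, 50 °C
Reagents that add atoms: none
Why: Proposed new method: Noyori-type asymmetric hydrogenation of enol lactones and alkylidene lactones with Ru(OAc)2(BINAP), here stretched to a tetrasubstituted bis(enol lactone): the chiral divalent ruthenium catalyst selects one of the two enantiotopic faces of 5 and adds H2 syn across C7=C8 (6), the now folded bicycle leaves only its convex face open so the second syn addition lands on the same side, and the resulting all-cis array of H7, H8, H8', H7' places both aryls endo and fixes all four stereocentres in one operation (whichever ligand hand delivers the drawn enantiomer is taken, to be confirmed on 7); closest known reactions: Ru–BINAP hydrogenation of 4-methylene-γ-butyrolactones, 2-alkylidene-γ-butyrolactones and diketene.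

Step 4
Reactants: 7 endo,endo dilactone
Product: 9 (1R,2S,5R,6R)-1-hydroxy-2,6-bis(4-hydroxy-3-methoxyphenyl)-3,7-dioxabicyclo[3.3.0]octane-4,8-dione (endo,endo 8-hydroxy dilactone), via trisodium enolate 8 (not isolated)
Conditions: NaN(SiMe3)2 (3.3 equiv), THF/DMPU, −78 °C; 2-(phenylsulfonyl)-3-phenyloxaziridine (1.2 equiv), −78 °C; AcOH, −78 °C
Reagents that add atoms: 2-(phenylsulfonyl)-3-phenyloxaziridine (Davis oxaziridine), O=S(=O)(c1ccccc1)N1OC1c1ccccc1
Why: Enolate α-hydroxylation (Davis oxidation): two equivalents of base give the bis(phenoxide), the third forms ring-fusion enolate 8, and the oxaziridine can deliver oxygen only to the face that keeps the 5/5 system cis-fused, i.e. the convex face cis to H8' and anti to both aryls, so OH takes the place of H8 with retention (new centre C8); C2 symmetry of 7 makes the two ring-fusion positions equivalent, and at −78 °C with a cold quench the phenoxides do not expel the lactone carboxylates and the β-hydroxy lactone does not undergo retro-aldol cleavage.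

Step 5
Reactants: 9 endo,endo 8-hydroxy dilactone
Product: 11 (1S,2S,5R,6R)-2,6-bis(4-hydroxy-3-methoxyphenyl)-3,7-dioxabicyclo[3.3.0]octan-1-ol (target), via bis(lactol) 10 (not isolated)
Conditions: iBu2AlH (5.2 equiv), CH2Cl2/THF, −78 °C; then Et3SiH, BF3·OEt2, −78 to −40 °C; aq. potassium sodium tartrate
Reagents that add atoms: none
Why: Kraus lactone-to-ether reduction (lactol formation, then ionic hydrogenation of the oxocarbenium ions): iBu2AlH stops at bis(lactol) aluminate 10 and masks the two phenols and the tertiary alcohol as aluminium alkoxides, BF3·OEt2/Et3SiH then replace the anomeric oxygens at C9 and C9' by hydrogen, and since no stereocentre is involved and the endo benzylic C–O bonds are not ionised at low temperature the configuration of 9 is carried into 11.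

**Compound list**

1 | ferulic acid, (E)-3-(4-hydroxy-3-methoxyphenyl)prop-2-enoic acid | COc1cc(/C=C/C(=O)O)ccc1O | starting material
2 | 8–8' bis(quinone methide) diacid, rac-(2R,3R)-2,3-bis[(3-methoxy-4-oxocyclohexa-2,5-dien-1-ylidene)methyl]butanedioic acid (racemic, one enantiomer drawn; exocyclic C=C geometry not fixed; not isolated) | OC(=O)[C@H](C=C1C=CC(=O)C(OC)=C1)[C@@H](C=C1C=CC(=O)C(OC)=C1)C(=O)O | intermediate
3 | racemic exo,exo dilactone, rac-(1S,2S,5S,6S)-2,6-bis(4-hydroxy-3-methoxyphenyl)-3,7-dioxabicyclo[3.3.0]octane-4,8-dione (one enantiomer drawn; each aryl cis to both ring-fusion H) | COc1cc([C@H]2OC(=O)[C@H]3[C@@H]2C(=O)O[C@@H]3c2ccc(O)c(OC)c2)ccc1O | intermediate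
4 | half-dehydrogenated lactone, rac-(5S,6S)-2,6-bis(4-hydroxy-3-methoxyphenyl)-3,7-dioxabicyclo[3.3.0]oct-1-ene-4,8-dione (one C7=C8 enol-lactone bond; remaining aryl cis to the remaining ring-fusion H; racemic, one enantiomer drawn; not isolated) | COc1cc(C2=C3C(=O)O[C@H](c4ccc(O)c(OC)c4)[C@H]3C(=O)O2)ccc1O | intermediate
5 | 3,6-bis(4-hydroxy-3-methoxyphenyl)furo[3,4-c]furan-1,4-dione (planar, achiral; C7=C8 and C7'=C8' enol-lactone double bonds) | COc1cc(C2=C3C(=O)OC(c4ccc(O)c(OC)c4)=C3C(=O)O2)ccc1O | intermediate
6 | half-hydrogenated lactone, (5S,6R)-2,6-bis(4-hydroxy-3-methoxyphenyl)-3,7-dioxabicyclo[3.3.0]oct-1-ene-4,8-dione (H7 and H8 cis; C7'=C8' still present; not isolated) | COc1cc(C2=C3C(=O)O[C@@H](c4ccc(O)c(OC)c4)[C@H]3C(=O)O2)ccc1O | intermediate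
7 | endo,endo dilactone, (1S,2R,5S,6R)-2,6-bis(4-hydroxy-3-methoxyphenyl)-3,7-dioxabicyclo[3.3.0]octane-4,8-dione (H7, H8, H8', H7' all cis; both aryls trans to the ring-fusion H) | COc1cc([C@@H]2OC(=O)[C@H]3[C@@H]2C(=O)O[C@H]3c2ccc(O)c(OC)c2)ccc1O | intermediate
8 | trisodium salt of 7: ring-fusion (C8) lactone enolate, both phenols as phenoxides (not isolated) | [Na+].[Na+].[Na+].COc1cc([C@@H]2OC([O-])=C3[C@@H]2C(=O)O[C@H]3c2ccc([O-])c(OC)c2)ccc1[O-] | intermediate
9 | endo,endo 8-hydroxy dilactone, (1R,2S,5R,6R)-1-hydroxy-2,6-bis(4-hydroxy-3-methoxyphenyl)-3,7-dioxabicyclo[3.3.0]octane-4,8-dione (OH cis to H8', trans to both aryls) | COc1cc([C@@H]2OC(=O)[C@@]3(O)[C@@H]2C(=O)O[C@H]3c2ccc(O)c(OC)c2)ccc1O | intermediate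
10 | bis(lactol), (1R,2S,5R,6R)-2,6-bis(4-hydroxy-3-methoxyphenyl)-3,7-dioxabicyclo[3.3.0]octane-1,4,8-triol (anomeric mixture at C9 and C9'; present in the flask as its aluminium alkoxide; not isolated) | COc1cc([C@@H]2OC(O)[C@@]3(O)[C@@H]2C(O)O[C@H]3c2ccc(O)c(OC)c2)ccc1O | intermediate
11 | (1S,2S,5R,6R)-2,6-bis(4-hydroxy-3-methoxyphenyl)-3,7-dioxabicyclo[3.3.0]octan-1-ol (CNP0138682.2) | COc1cc([C@@H]2OC[C@@]3(O)[C@@H]2CO[C@H]3c2ccc(O)c(OC)c2)ccc1O | target

**Step count and risks**

Total: 5 steps. Longest linear sequence: 5 steps (1 → 3 → 5 → 7 → 9 → 11).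

Risk 1 – step 2. The double DDQ dehydrogenation has no direct precedent on a dilactone, and the phenols may be over-oxidised instead. The fallback sets out from 3 and comes back at 9 without the planar intermediate. TBSCl/imidazole (DMF) converts 3 into the racemic exo,exo bis(tert-butyldimethylsilyl) dilactone F1. LiN(iPr)2 (2.3 equiv, THF/DMPU, −78 °C) removes both ring-fusion protons and gives the planar dilithium bis(enolate) F2, one face of which is covered by both aryl groups. 2-(Phenylsulfonyl)-3-phenyloxaziridine (1.0 equiv) and a cold acetic acid quench then deliver O to C8 and H to C8' from the open face; the second addition is forced cis by the ring fusion. This inverts both ring-fusion centres relative to the aryls and gives the racemic endo,endo bis(silyl) 8-hydroxy dilactone F3. Bu4NF/AcOH frees the phenols to give racemic 9, and preparative chromatography on a chiral phase removes the mirror-image hydroxy dilactone ent-9 F4. The price is a resolution in place of asymmetric catalysis.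

Risk 2 – step 3. Enantioselectivity on a tetrasubstituted, weakly chelating double bond is uncertain, and migration of the remaining double bond to C8=C8' in 6 would scramble C7'. The fallback sets out from 5 and comes back at 7, with resolution instead of asymmetric catalysis. Hydrogenation of 5 over Rh/Al2O3 (H2 4 bar, EtOAc, rt; chosen over palladium to avoid benzylic C–O hydrogenolysis) gives the same all-cis dilactone as the racemate, that is 7 together with the mirror-image endo,endo dilactone ent-7 F5. Preparative chromatography on a chiral stationary phase then delivers 7. The relative configuration (both aryls endo) does not depend on the chiral catalyst.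

Risk 3 – step 5. The endo benzylic C7–O and C7'–O bonds of a free-phenol furofuran may ionise under BF3·OEt2 and close again exo, or be cleaved reductively. The fallback sets out from 9 and comes back at 11 with no Lewis acid. TIPSCl/imidazole gives the bis(triisopropylsilyl) hydroxy dilactone F6. LiAlH4 (THF, 0 °C, inverse addition) reduces both lactones to the pentaol F7. MsCl (2.1 equiv)/pyridine at 0 °C sulfonylates only the two primary hydroxyls; the bis(methanesulfonate) F8, not isolated, closes both rings by 5-exo-tet attack of the benzylic hydroxyls on C9 and C9' (Williamson-type, retention at C7 and C7'). This gives the bis(triisopropylsilyl) ether of the target F9, and Bu4NF removes the silyl groups to give 11.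

**Further compounds**

F1 | step 2 | racemic exo,exo bis(tert-butyldimethylsilyl) dilactone (bis-TBS ether of 3; one enantiomer drawn) | COc1cc([C@@H]2OC(=O)[C@@H]3[C@H]2C(=O)O[C@H]3c2ccc(O[Si](C)(C)C(C)(C)C)c(OC)c2)ccc1O[Si](C)(C)C(C)(C)C
F2 | step 2 | dilithium bis(enolate) of F1 (planar at C8 and C8'; C7 and C7' unchanged; racemic, one enantiomer drawn) | [Li+].[Li+].COc1cc([C@@H]2OC([O-])=C3C2=C([O-])O[C@H]3c2ccc(O[Si](C)(C)C(C)(C)C)c(OC)c2)ccc1O[Si](C)(C)C(C)(C)C
F3 | step 2 | racemic endo,endo bis(tert-butyldimethylsilyl) 8-hydroxy dilactone (bis-TBS ether of racemic 9; one enantiomer drawn) | COc1cc([C@@H]2OC(=O)[C@@]3(O)[C@@H]2C(=O)O[C@H]3c2ccc(O[Si](C)(C)C(C)(C)C)c(OC)c2)ccc1O[Si](C)(C)C(C)(C)C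
F4 | step 2 | ent-9, (1S,2R,5S,6S)-1-hydroxy-2,6-bis(4-hydroxy-3-methoxyphenyl)-3,7-dioxabicyclo[3.3.0]octane-4,8-dione | COc1cc([C@H]2OC(=O)[C@]3(O)[C@H]2C(=O)O[C@@H]3c2ccc(O)c(OC)c2)ccc1O
F5 | step 3 | ent-7, (1R,2S,5R,6S)-2,6-bis(4-hydroxy-3-methoxyphenyl)-3,7-dioxabicyclo[3.3.0]octane-4,8-dione | COc1cc([C@H]2OC(=O)[C@@H]3[C@H]2C(=O)O[C@@H]3c2ccc(O)c(OC)c2)ccc1O
F6 | step 5 | bis(triisopropylsilyl) ether of 9 | COc1cc([C@@H]2OC(=O)[C@@]3(O)[C@@H]2C(=O)O[C@H]3c2ccc(O[Si](C(C)C)(C(C)C)C(C)C)c(OC)c2)ccc1O[Si](C(C)C)(C(C)C)C(C)C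
F7 | step 5 | pentaol, 2,3-bis(hydroxymethyl)-1,4-bis[3-methoxy-4-(triisopropylsilyloxy)phenyl]butane-1,2,4-triol with the configuration of 9 at all four centres | COc1cc([C@H](O)[C@@H](CO)[C@](O)(CO)[C@@H](O)c2ccc(O[Si](C(C)C)(C(C)C)C(C)C)c(OC)c2)ccc1O[Si](C(C)C)(C(C)C)C(C)C
F8 | step 5 | bis(methanesulfonate) of F7 at the two primary hydroxyls (C9 and C9'; not isolated) | COc1cc([C@H](O)[C@@H](COS(C)(=O)=O)[C@](O)(COS(C)(=O)=O)[C@@H](O)c2ccc(O[Si](C(C)C)(C(C)C)C(C)C)c(OC)c2)ccc1O[Si](C(C)C)(C(C)C)C(C)C
F9 | step 5 | bis(triisopropylsilyl) ether of 11 | COc1cc([C@@H]2OC[C@@]3(O)[C@@H]2CO[C@H]3c2ccc(O[Si](C(C)C)(C(C)C)C(C)C)c(OC)c2)ccc1O[Si](C(C)C)(C(C)C)C(C)C
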